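**Strategy.** The target is cut at O1–C2 of the tetrahydropyran (ring numbered O1, C2 arylethyl, C4 acetoxy, C6 aryl) and at the first bond of the C2 side arm. C2 carries the ring oxygen plus a two-carbon arm, which is what remains when a hydroxyl adds to a terminal alkene under palladium and the resulting alkylmetal picks up carbon monoxide. One operation therefore closes the ring, sets C2 cis to C6 and delivers a CH2CO2Me handle whose ester carbon becomes the benzylic CH2 of the arm. The precursor is a syn (1S,3S)-1-aryl-3-silyloxyhex-5-en-1-ol with a free benzylic hydroxyl and a benzyl-protected catechol.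

Key step: step 9

Remark: ring atoms are numbered O1, C2 (carbon bearing the arm), C4 (oxygenated carbon), C6 (aryl carbon) throughout; the alkene geometry of 19–21 is left undefined because step 15 removes it; 4-(benzyloxy)-3-methoxybenzyl alcohol and PPh3·HBr are taken as commercial.

**Step 1**
Reactants: 1 3,4-dihydroxy-5-methoxybenzaldehyde (5-hydroxyvanillin)
Product: 2 3,4-bis(benzyloxy)-5-methoxybenzaldehyde
Conditions: BnBr (2.3 equiv), K2CO3, DMF, 60 °C
Reagents that add atoms: benzyl bromide, BrCc1ccccc1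
Why: Williamson etherification of both catechol phenoxides with a reactive benzylic halide under carbonate base, which leaves the aldehyde untouched.

**Step 2**
Reactants: 2 3,4-bis(benzyloxy)-5-methoxybenzaldehyde
Product: 3 2-[3,4-bis(benzyloxy)-5-methoxyphenyl]-1,3-dithiane
Conditions: HS(CH2)3SH, BF3·OEt2 (cat.), CH2Cl2, 0 °C
Reagents that add atoms: propane-1,3-dithiol, SCCCS
Why: Lewis-acid-catalysed dithioacetalisation of an aromatic aldehyde, with catalytic BF3·OEt2 at 0 °C being too mild to cleave aryl benzyl ethers.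

**Step 3**
Reactants: 4 (S)-epichlorohydrin
Product: 5 (S)-1-chloropent-4-en-2-ol
Conditions: CH2=CHMgBr, CuI (10 mol %), THF, −78 → −20 °C; aq. NH4Cl
Reagents that add atoms: vinylmagnesium bromide, C=C[Mg]Br
Why: Copper-catalysed Grignard opening of the epoxide at its unsubstituted carbon, which does not touch the stereocentre, so the (S) configuration is carried over.

**Step 4**
Reactants: 5 (S)-1-chloropent-4-en-2-ol
Product: 6 (S)-2-allyloxirane (1,2-epoxy-4-pentene)
Conditions: NaOH (powdered), Et2O, rt; distillation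
Reagents that add atoms: none
Why: Intramolecular Williamson closure of the chlorohydrin at the primary chloride, in which the carbinol C–O bond is never broken and the (S) centre is retained.

**Step 5**
Reactants: 3 2-[3,4-bis(benzyloxy)-5-methoxyphenyl]-1,3-dithiane; 6 (S)-2-allyloxirane
Product: 8 (2S)-1-{2-[3,4-bis(benzyloxy)-5-methoxyphenyl]-1,3-dithian-2-yl}pent-4-en-2-ol, via 2-lithio-1,3-dithiane 7 (not isolated)
Conditions: n-BuLi, THF, −78 → −20 °C; then 6, −20 °C → rt; aq. NH4Cl
Reagents that add atoms: none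
Why: Corey–Seebach umpolung in which the aryl-stabilised dithiane anion opens the terminal epoxide by SN2 attack at its CH2 carbon, leaving the (S) carbinol centre intact.

**Step 6**
Reactants: 8 (2S)-1-{2-[3,4-bis(benzyloxy)-5-methoxyphenyl]-1,3-dithian-2-yl}pent-4-en-2-ol
Product: 9 tert-butyl{[(2S)-1-{2-[3,4-bis(benzyloxy)-5-methoxyphenyl]-1,3-dithian-2-yl}pent-4-en-2-yl]oxy}dimethylsilane
Conditions: TBSOTf, 2,6-lutidine, CH2Cl2, 0 °C; aq. NaHCO3
Reagents that add atoms: tert-butyldimethylsilyl triflate, CC(C)(C)[Si](C)(C)OS(=O)(=O)C(F)(F)F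
Why: Silyl triflate silylation of a hindered secondary alcohol with a non-nucleophilic pyridine base, which caps this oxygen so that the later benzylic hydroxyl is the only free one.

**Step 7**
Reactants: 9 tert-butyl{[(2S)-1-{2-[3,4-bis(benzyloxy)-5-methoxyphenyl]-1,3-dithian-2-yl}pent-4-en-2-yl]oxy}dimethylsilane
Product: 10 (3S)-1-[3,4-bis(benzyloxy)-5-methoxyphenyl]-3-[(tert-butyldimethylsilyl)oxy]hex-5-en-1-one
Conditions: MeI (excess), CaCO3, MeCN/H2O (9:1), 45 °C
Reagents that add atoms: water, O
Why: Alkylative dithiane hydrolysis in which S-methylation turns sulfur into a leaving group and water delivers the aryl ketone under carbonate buffering that spares the silyl ether, the alkene and the benzyl ethers.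

**Step 8**
Reactants: 10 (3S)-1-[3,4-bis(benzyloxy)-5-methoxyphenyl]-3-[(tert-butyldimethylsilyl)oxy]hex-5-en-1-one
Product: 11 (1S,3S)-1-[3,4-bis(benzyloxy)-5-methoxyphenyl]-3-[(tert-butyldimethylsilyl)oxy]hex-5-en-1-ol (syn)
Conditions: RuCl(p-cymene)[(S,S)-TsDPEN] (2 mol %), HCO2H/Et3N (5:2), DMF, 40 °C
Reagents that add atoms: none
Why: Noyori asymmetric transfer hydrogenation in which the (S,S)-TsDPEN ruthenium hydride distinguishes the aryl from the alkyl flank of the ketone and should deliver hydride to give the (S) carbinol under catalyst control (the sense known for aryl alkyl ketones), syn to the C3 silyloxy centre, without reducing the isolated alkene.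

**Step 9**
Reactants: 11 (1S,3S)-1-[3,4-bis(benzyloxy)-5-methoxyphenyl]-3-[(tert-butyldimethylsilyl)oxy]hex-5-en-1-ol
Product: 14 methyl 2-[(2R,4S,6S)-6-[3,4-bis(benzyloxy)-5-methoxyphenyl]-4-[(tert-butyldimethylsilyl)oxy]oxan-2-yl]acetate, via alkylpalladium chloride 12 (not isolated), via acylpalladium chloride 13 (not isolated)
Conditions: PdCl2 (10 mol %), CuCl2 (3 equiv), CO (1 atm), MeOH/MeCN (1:1), rt; aq. NaHCO3
Reagents that add atoms: carbon monoxide, [C-]#[O+]; methanol, CO
Why: PdCl2 activates the terminal C=C as a π-complex and the free benzylic hydroxyl adds to its inner carbon from the face opposite the metal, giving σ-alkyl species 12 of divalent palladium, which takes up CO to give acyl species 13; methanol cleaves 13 to ester 14, and the zerovalent palladium released is returned to the divalent state by CuCl2. The closest known reaction type is the intramolecular alkoxycarbonylation (oxypalladation–carbonylation) of hydroxy alkenes to cis-2,6-disubstituted tetrahydropyranylacetates. The oxane ring closes in a 6-exo-trig mode, forming O1–C2, and the CH2–C(=O) bond follows from the CO insertion. The new C2 stereocentre (R in 14) should be set by a chair-like transition state with the C6 aryl group and the coordinated alkene both equatorial, so the arm lands cis to the aryl group, while the C4 silyloxy group, fixed axial by the syn relationship in 11, would clash 1,3-diaxially with an axial alkene and so further disfavours the trans closure. The step needs chemoselectivity (one nucleophilic oxygen, ester formation ahead of β-hydride loss or lactone formation) and 2,6-cis diastereoselectivity: the silyl cap leaves only the C1 hydroxyl free and blocks bridged lactone formation, the CO atmosphere lets insertion outrun β-hydride elimination, and the equatorial preference of the aryl group secures the cis ring.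

**Step 10**
Reactants: 14 methyl 2-[(2R,4S,6S)-6-[3,4-bis(benzyloxy)-5-methoxyphenyl]-4-[(tert-butyldimethylsilyl)oxy]oxan-2-yl]acetate
Product: 15 2-[(2R,4S,6S)-6-[3,4-bis(benzyloxy)-5-methoxyphenyl]-4-[(tert-butyldimethylsilyl)oxy]oxan-2-yl]acetaldehyde
Conditions: i-Bu2AlH (1.1 equiv), CH2Cl2, −78 °C; MeOH, then aq. KNaC4H4O6
Reagents that add atoms: none
Why: Partial ester reduction with i-Bu2AlH at low temperature, where the tetrahedral aluminium hemiacetal (stabilised by the β ring oxygen) persists until work-up and then releases the aldehyde.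

**Step 11**
Reactants: 16 4-(benzyloxy)-3-methoxybenzyl alcohol
Product: 17 [4-(benzyloxy)-3-methoxybenzyl]triphenylphosphonium bromide
Conditions: PPh3·HBr, MeCN, reflux
Reagents that add atoms: triphenylphosphine hydrobromide, [Br-].c1ccc([PH+](c2ccccc2)c2ccccc2)cc1
Why: Direct phosphonium salt formation from an electron-rich benzylic alcohol, in which HBr activates the hydroxyl and triphenylphosphine captures the benzylic electrophile by nucleophilic substitution.

**Step 12**
Reactants: 17 [4-(benzyloxy)-3-methoxybenzyl]triphenylphosphonium bromide; 15 2-[(2R,4S,6S)-6-[3,4-bis(benzyloxy)-5-methoxyphenyl]-4-[(tert-butyldimethylsilyl)oxy]oxan-2-yl]acetaldehyde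
Product: 19 (2S,4S,6S)-2-{3-[4-(benzyloxy)-3-methoxyphenyl]prop-2-en-1-yl}-6-[3,4-bis(benzyloxy)-5-methoxyphenyl]-4-[(tert-butyldimethylsilyl)oxy]oxane (mixture of alkene isomers), via phosphorus ylide 18 (not isolated)
Conditions: NaN(SiMe3)2, THF, 0 °C; then 15, −78 °C → rt
Reagents that add atoms: none
Why: Wittig olefination with a semi-stabilised benzylidene ylide, whose alkene geometry is irrelevant because step 15 saturates the double bond, and whose low-temperature addition should suppress β-elimination of the ring oxygen.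

**Step 13**
Reactants: 19 (2S,4S,6S)-2-{3-[4-(benzyloxy)-3-methoxyphenyl]prop-2-en-1-yl}-6-[3,4-bis(benzyloxy)-5-methoxyphenyl]-4-[(tert-butyldimethylsilyl)oxy]oxane
Product: 20 (2S,4S,6S)-2-{3-[4-(benzyloxy)-3-methoxyphenyl]prop-2-en-1-yl}-6-[3,4-bis(benzyloxy)-5-methoxyphenyl]oxan-4-ol
Conditions: Bu4NF, THF, rt; aq. NH4Cl
Reagents that add atoms: none
Why: Fluoride-driven silyl ether cleavage (strong Si–F bond), to which the benzyl ethers, the styrene and the ring stereocentres are inert.

**Step 14**
Reactants: 20 (2S,4S,6S)-2-{3-[4-(benzyloxy)-3-methoxyphenyl]prop-2-en-1-yl}-6-[3,4-bis(benzyloxy)-5-methoxyphenyl]oxan-4-ol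
Product: 21 (2S,4S,6S)-2-{3-[4-(benzyloxy)-3-methoxyphenyl]prop-2-en-1-yl}-6-[3,4-bis(benzyloxy)-5-methoxyphenyl]oxan-4-yl acetate
Conditions: Ac2O, pyridine, DMAP (cat.), CH2Cl2, rt
Reagents that add atoms: acetic anhydride, CC(=O)OC(C)=O
Why: DMAP-catalysed acylation of the axial secondary alcohol with acetic anhydride, which touches no stereocentre.

**Step 15**
Reactants: 21 (2S,4S,6S)-2-{3-[4-(benzyloxy)-3-methoxyphenyl]prop-2-en-1-yl}-6-[3,4-bis(benzyloxy)-5-methoxyphenyl]oxan-4-yl acetate
Product: 22 (2S,4S,6S)-6-(3,4-dihydroxy-5-methoxyphenyl)-2-[2-(4-hydroxy-3-methoxyphenyl)ethyl]oxan-4-yl acetate (CNP0143286.2)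
Conditions: H2 (1 atm), 10% Pd/C, EtOAc, rt
Reagents that add atoms: none
Why: Heterogeneous catalytic hydrogenation over Pd/C should saturate the styrene and hydrogenolyse the three aryl benzyl ethers in one operation, while in neutral ethyl acetate the cyclic benzylic C6–O1 bond and the acetate should persist.

**Compound list**

1 | 3,4-dihydroxy-5-methoxybenzaldehyde (5-hydroxyvanillin) | COc1cc(C=O)cc(O)c1O | starting material
2 | 3,4-bis(benzyloxy)-5-methoxybenzaldehyde | COc1cc(C=O)cc(OCc2ccccc2)c1OCc1ccccc1 | intermediate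
3 | 2-[3,4-bis(benzyloxy)-5-methoxyphenyl]-1,3-dithiane | COc1cc(C2SCCCS2)cc(OCc2ccccc2)c1OCc1ccccc1 | intermediate
4 | (S)-epichlorohydrin | ClC[C@@H]1CO1 | starting material
5 | (S)-1-chloropent-4-en-2-ol | ClC[C@@H](O)CC=C | intermediate
6 | (S)-2-allyloxirane | C=CC[C@H]1CO1 | intermediate
7 | 2-[3,4-bis(benzyloxy)-5-methoxyphenyl]-2-lithio-1,3-dithiane | COc1cc(C2([Li])SCCCS2)cc(OCc2ccccc2)c1OCc1ccccc1 | intermediate (not isolated)
8 | (2S)-1-{2-[3,4-bis(benzyloxy)-5-methoxyphenyl]-1,3-dithian-2-yl}pent-4-en-2-ol | C=CC[C@H](O)CC1(c2cc(OC)c(OCc3ccccc3)c(OCc3ccccc3)c2)SCCCS1 | intermediate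
9 | tert-butyl{[(2S)-1-{2-[3,4-bis(benzyloxy)-5-methoxyphenyl]-1,3-dithian-2-yl}pent-4-en-2-yl]oxy}dimethylsilane | C=CC[C@H](O[Si](C)(C)C(C)(C)C)CC1(c2cc(OC)c(OCc3ccccc3)c(OCc3ccccc3)c2)SCCCS1 | intermediate
10 | (3S)-1-[3,4-bis(benzyloxy)-5-methoxyphenyl]-3-[(tert-butyldimethylsilyl)oxy]hex-5-en-1-one | C=CC[C@H](O[Si](C)(C)C(C)(C)C)CC(=O)c1cc(OC)c(OCc2ccccc2)c(OCc2ccccc2)c1 | intermediate
11 | (1S,3S)-1-[3,4-bis(benzyloxy)-5-methoxyphenyl]-3-[(tert-butyldimethylsilyl)oxy]hex-5-en-1-ol | C=CC[C@H](O[Si](C)(C)C(C)(C)C)C[C@H](O)c1cc(OCc2ccccc2)c(OCc2ccccc2)c(OC)c1 | intermediate (key-step precursor)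
12 | {[(2R,4R,6S)-6-[3,4-bis(benzyloxy)-5-methoxyphenyl]-4-[(tert-butyldimethylsilyl)oxy]oxan-2-yl]methyl}palladium chloride | Cl[Pd]C[C@H]1C[C@H](O[Si](C)(C)C(C)(C)C)C[C@@H](c2cc(OCc3ccccc3)c(OCc3ccccc3)c(OC)c2)O1 | intermediate (not isolated)
13 | {2-[(2R,4S,6S)-6-[3,4-bis(benzyloxy)-5-methoxyphenyl]-4-[(tert-butyldimethylsilyl)oxy]oxan-2-yl]acetyl}palladium chloride | Cl[Pd]C(=O)C[C@H]1C[C@H](O[Si](C)(C)C(C)(C)C)C[C@@H](c2cc(OCc3ccccc3)c(OCc3ccccc3)c(OC)c2)O1 | intermediate (not isolated)
14 | methyl 2-[(2R,4S,6S)-6-[3,4-bis(benzyloxy)-5-methoxyphenyl]-4-[(tert-butyldimethylsilyl)oxy]oxan-2-yl]acetate | COC(=O)C[C@H]1C[C@H](O[Si](C)(C)C(C)(C)C)C[C@@H](c2cc(OCc3ccccc3)c(OCc3ccccc3)c(OC)c2)O1 | intermediate (key-step product)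
15 | 2-[(2R,4S,6S)-6-[3,4-bis(benzyloxy)-5-methoxyphenyl]-4-[(tert-butyldimethylsilyl)oxy]oxan-2-yl]acetaldehyde | O=CC[C@H]1C[C@H](O[Si](C)(C)C(C)(C)C)C[C@@H](c2cc(OCc3ccccc3)c(OCc3ccccc3)c(OC)c2)O1 | intermediate
16 | 4-(benzyloxy)-3-methoxybenzyl alcohol | COc1cc(CO)ccc1OCc1ccccc1 | starting material
17 | [4-(benzyloxy)-3-methoxybenzyl]triphenylphosphonium bromide | COc1cc(C[P+](c2ccccc2)(c2ccccc2)c2ccccc2)ccc1OCc1ccccc1.[Br-] | intermediate
18 | [4-(benzyloxy)-3-methoxybenzylidene]triphenylphosphorane | COc1cc(C=P(c2ccccc2)(c2ccccc2)c2ccccc2)ccc1OCc1ccccc1 | intermediate (not isolated)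
19 | (2S,4S,6S)-2-{3-[4-(benzyloxy)-3-methoxyphenyl]prop-2-en-1-yl}-6-[3,4-bis(benzyloxy)-5-methoxyphenyl]-4-[(tert-butyldimethylsilyl)oxy]oxane, alkene isomers | COc1cc(C=CC[C@H]2C[C@H](O[Si](C)(C)C(C)(C)C)C[C@@H](c3cc(OCc4ccccc4)c(OCc4ccccc4)c(OC)c3)O2)ccc1OCc1ccccc1 | intermediate
20 | (2S,4S,6S)-2-{3-[4-(benzyloxy)-3-methoxyphenyl]prop-2-en-1-yl}-6-[3,4-bis(benzyloxy)-5-methoxyphenyl]oxan-4-ol | COc1cc(C=CC[C@H]2C[C@H](O)C[C@@H](c3cc(OCc4ccccc4)c(OCc4ccccc4)c(OC)c3)O2)ccc1OCc1ccccc1 | intermediate
21 | (2S,4S,6S)-2-{3-[4-(benzyloxy)-3-methoxyphenyl]prop-2-en-1-yl}-6-[3,4-bis(benzyloxy)-5-methoxyphenyl]oxan-4-yl acetate | COc1cc(C=CC[C@H]2C[C@H](OC(C)=O)C[C@@H](c3cc(OCc4ccccc4)c(OCc4ccccc4)c(OC)c3)O2)ccc1OCc1ccccc1 | intermediate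
22 | (2S,4S,6S)-6-(3,4-dihydroxy-5-methoxyphenyl)-2-[2-(4-hydroxy-3-methoxyphenyl)ethyl]oxan-4-yl acetate | COc1cc(CC[C@H]2C[C@H](OC(C)=O)C[C@@H](c3cc(O)c(O)c(OC)c3)O2)ccc1O | target

**Step count.** Total: 15 steps. Longest linear sequence: 12 steps (steps 1, 2, 5–10, 12–15 from compound 1; the branch from compound 4 through steps 3 and 4 is equally long).

**Steps most likely to fail**

Step 9. The HCl liberated as the copper oxidant is consumed may solvolyse the electron-rich benzylic alcohol or strip the silyl ether before ring closure. β-Hydride loss from the alkylpalladium may also compete with CO capture, and the closure may not be cleanly cis-selective. The fallback sets out from 11 and replaces the metal-mediated closure by a conjugate addition. Cross-metathesis of 11 with methyl acrylate (second-generation Hoveyda–Grubbs catalyst, CH2Cl2, 40 °C) should give methyl (2E,5S,7S)-7-[3,4-bis(benzyloxy)-5-methoxyphenyl]-5-[(tert-butyldimethylsilyl)oxy]-7-hydroxyhept-2-enoate F1. Intramolecular oxa-Michael addition of its benzylic hydroxyl under equilibrating base (catalytic KOt-Bu, THF, 0 °C) should then close the ring to the thermodynamically preferred 2,6-cis ester, rejoining the route at 14.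

Step 8. Facial selectivity may be poor if the resident C3 centre and its bulky silyloxy chain disturb the catalyst's aryl/alkyl discrimination. Turnover may also be slow with a para-alkoxy aryl ketone, giving formic acid time to erode the silyl ether. The fallback sets out from 10 and changes the mode of hydride delivery to a Corey–Bakshi–Shibata reduction: (R)-2-methyl-CBS-oxazaborolidine with catecholborane in toluene at −78 °C. There the Lewis-acid-bound ketone receives hydride from the coordinated borane on the same face, and the terminal alkene is not hydroborated at that temperature. It returns directly to 11; no new compound is made on the way (F0).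

Step 15. Over-reduction by hydrogenolysis of the benzylic C6–O1 ring bond next to the electron-rich arene may open the tetrahydropyran, and stopping early may leave benzyl ethers in place. The fallback sets out from 21 and avoids heterogeneous palladium. Homogeneous hydrogenation with RhCl(PPh3)3 and H2 in benzene/EtOH should saturate only the alkene and give (2S,4S,6S)-6-[3,4-bis(benzyloxy)-5-methoxyphenyl]-2-{2-[4-(benzyloxy)-3-methoxyphenyl]ethyl}oxan-4-yl acetate F2. Lewis-acid debenzylation with BCl3 and pentamethylbenzene as benzyl-cation scavenger in CH2Cl2 at −78 °C should then free the three phenols, arriving at 22.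

**Further compounds**

F1 | step 9 | methyl (2E,5S,7S)-7-[3,4-bis(benzyloxy)-5-methoxyphenyl]-5-[(tert-butyldimethylsilyl)oxy]-7-hydroxyhept-2-enoate | COC(=O)/C=C/C[C@H](O[Si](C)(C)C(C)(C)C)C[C@H](O)c1cc(OCc2ccccc2)c(OCc2ccccc2)c(OC)c1
F0 | step 8 | none | none
F2 | step 15 | (2S,4S,6S)-6-[3,4-bis(benzyloxy)-5-methoxyphenyl]-2-{2-[4-(benzyloxy)-3-methoxyphenyl]ethyl}oxan-4-yl acetate | COc1cc(CC[C@H]2C[C@H](OC(C)=O)C[C@@H](c3cc(OCc4ccccc4)c(OCc4ccccc4)c(OC)c3)O2)ccc1OCc1ccccc1
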